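The isomer of the product serves as the clock of this flask: its rate of gain, not its level, shows whether 0.14 M of substrate is still working at 15 d.

| flask | substrate | remark | time |
|---|---|---|---|
| dawn | 0.070 M | run made earlier |  |
| winter | 0.11 M | run made earlier |  |
| flask | 0.14 M |  | 15 d |

| run | time / d | target / % | isomer of the product / % |
|---|---|---|---|
| dawn | 1.25 | 28.2 | 38.2 |
| dawn | 2.08 | 24.8 | 47.2 |
| dawn | 3.00 | 21.3 | 50.5 |
| dawn | 5.00 | 19.2 | 54.8 |
| dawn | 10.0 | 19.5 | 56.2 |
| dawn | 15.0 | 20.0 | 53.1 |
| winter | 1.25 | 28.0 | 38.5 |
| winter | 2.08 | 24.2 | 48.9 |
| winter | 3.00 | 21.1 | 53.2 |
| winter | 5.00 | 20.1 | 54.0 |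
| winter | 10.0 | 18.1 | 55.0 |
| winter | 15.0 | 19.3 | 55.6 |

(scatter of a reading: 1 percentage point)

- for target the crystals are counted in
- as a solid, counted per litre of solution: crystals
- the earlier runs were read with a standard deviation of 1 percentage point
- steps thought possible: crystals <-> target; substrate -> intermediate; intermediate <-> target; intermediate <-> isomer of the product
- the reaction counts as stopped when no species that holds the substrate changes by six tenths of a point or more over the second half of the time

- at 15 d, what has stopped the reaction, if anything has (all of the substrate has reacted / forward and back rates have come level / it is still moving)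
- target at 15 d, in percent of the substrate charged
- isomer of the product at 15 d, in percent of the substrate charged

Averaged over the dawn and winter runs, the isomer gains 0.117 d⁻¹ of the charge between the first two readings, but 0.0413 d⁻¹ between the next two. The rate therefore falls by a factor of 2.83 across 0.875 d. Taken singly, dawn reads 3.02 and winter 2.68, so the charge leaves no clear mark on the slowing.

Freezing that factor gives 0.583 d as h, the halving time of the isomer's rate of gain, in the usual term a relaxation half-life. The halvings after 3.00 d add up to the rate there times 1.44 h, so this reckoning levels the isomer near 53.9%. After 7.50 d, it leaves 0.0096 percentage points still to come, less than the scatter of a reading. The reckoning thus expects a standstill, but the readings show no substrate, so they do not say what ended the reaction.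

The forecast stands higher on the isomer, with 19.4% target, 55% isomer and, for the end, "forward and back rates have come level", since the readings, in its words, “point to reversible equilibrium among intermediate, target and isomer”.

The flask gives 20.0% target and 55.9% isomer at 15 d, and the end is that all of the substrate has reacted, with 0% substrate left.

    crystals ⇌ target, rate k1*(cs1 - [target]) while solid is left; crystals form when [target] > cs1 (solubility = 0.120 M, k = 2.03 h⁻¹)
    substrate → intermediate (k = 0.436 h⁻¹)
    intermediate ⇌ target (K = 0.831, k = 0.328 h⁻¹)
    intermediate ⇌ isomer of the product (K = 2.32, k = 0.0424 h⁻¹)

The isomer stands 2 points above the reckoned level. From 7.50 d to 15 d, a stretch that the h read from the readings counts as about 12.9 halvings, the shares in this flask change by at most 0.041 points, less than the scatter of a reading. Carried to the neighbour flask of 0.056 M substrate, the same h puts 25.7 halvings into 15 d, and that flask stands at 20.0% target and 55.9% isomer.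

The readings are calculated from invented constants; the scatter is artificial.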